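**Retrosynthetic overview**
1. Last bond: C6–prenyl, by face-selective palladium allylation of the ring-opened lactone; the carbocycle is dearomatised last and C6 is set here.
2. Lactone ring (transient): carbene-catalysed [3+3] annulation of (E)-hex-2-enal onto C8/O7 of the 6-alkylchromanone sets the hexanoic acid stereocentre; the lactone is opened in the final step.
3. C6–CH2 bond: reductive alkylation of 5,7-dihydroxy-2,2-dimethylchroman-4-one (pyranone ring, formed first from phloroglucinol) with a trans-cyclobutane aldehyde.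
4. Key bond: cyclobutane C2–isopropenyl, made with reversed polarity. The cyclobutene enal acts as a nickel homoenolate (β-nucleophile) toward 2-bromopropene, so two electrophilic carbons are joined and both ring stereocentres are set.
5. Cyclobutane ring: enamine/acrylonitrile [2+2], then Hofmann elimination and nitrile reduction.

Assumption: core positions are numbered as in chroman-4-one (O1, C2, C3, C4, C4a, C5 to C8, C8a) throughout, also after dearomatisation.
Assumption: where the configuration of a chiral catalyst is specified, the enantiomer given is the one taken to deliver the drawn configuration; the antipode is used if the first run shows the opposite sense.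
Assumption: the dimethylamine enamine of isobutyraldehyde is bought as such.

**Step 1**
Reactants: 1 phloroglucinol (benzene-1,3,5-triol); 2 3-methylbut-2-enoic acid
Product: 4 5,7-dihydroxy-2,2-dimethylchroman-4-one, via aryl enone 3 (not isolated)
Conditions: MeSO3H, P2O5, 70 °C
Reagents that add atoms: none
Why: Friedel–Crafts acylation of the symmetric triphenol by the acylium ion from 2 is followed by acid-catalysed oxa-Michael closure of enone 3 onto an ortho hydroxyl, a standard one-pot chromanone synthesis that creates no stereocentre.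

**Step 2**
Reactants: 5 N,N,2-trimethylprop-1-en-1-amine; 6 acrylonitrile
Product: 7 2-(dimethylamino)-3,3-dimethylcyclobutane-1-carbonitrile (racemic cis/trans mixture)
Conditions: MeCN, sealed tube, 110 °C
Reagents that add atoms: none
Why: Thermal stepwise enamine–acrylonitrile [2+2] cycloaddition, in which the nucleophilic gem-dimethyl carbon of the enamine attacks the acrylonitrile terminus and the nitrile-stabilised carbanion closes onto the iminium carbon, gives this regiochemistry; both stereocentres are erased in step 3.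

**Step 3**
Reactants: 7 2-(dimethylamino)-3,3-dimethylcyclobutane-1-carbonitrile
Product: 9 3,3-dimethylcyclobut-1-ene-1-carbonitrile, via trimethylammonium iodide 8 (not isolated)
Conditions: MeI, MeCN, 23 °C; then K2CO3, 40 °C
Reagents that add atoms: iodomethane CI (its methyl group is found in intermediate 8 only; none of its atoms remain in 9)
Why: Exhaustive N-methylation makes the amine a leaving group β to the nitrile-acidified C1–H, so mild base effects a Hofmann elimination (E1cB) that can only give the conjugated cyclobutene because C3 is quaternary.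

**Step 4**
Reactants: 9 3,3-dimethylcyclobut-1-ene-1-carbonitrile
Product: 11 3,3-dimethylcyclobut-1-ene-1-carbaldehyde, via N-alumino imine 10 (not isolated)
Conditions: iBu2AlH, CH2Cl2, −78 °C; then 1 M HCl, 0 °C (product carried on in solution)
Reagents that add atoms: water O
Why: Partial reduction of a nitrile: iBu2AlH adds once to give the stable N-alumino imine 10, which is hydrolysed to the enal on work-up without touching the cyclobutene.

**Step 5 (key step)**
Reactants: 11 3,3-dimethylcyclobut-1-ene-1-carbaldehyde; 12 2-bromopropene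
Product: 14 (1R,2R)-3,3-dimethyl-2-(prop-1-en-2-yl)cyclobutane-1-carbaldehyde, via silyl enol ether 13 (not isolated)
Conditions: NiBr2(MeOCH2CH2OMe) (10 mol %), C2-symmetric 4,4'-di-tert-butyl-4,4',5,5'-tetrahydro-2,2'-bioxazole (12 mol %, whichever enantiomer leads to the 2R series), Mn powder, Me3SiCl, DMF, 0 → 23 °C; then K2CO3 (cat.), MeOH/H2O, 0 °C
Reagents that add atoms: chlorotrimethylsilane C[Si](C)(C)Cl (its silyl group is found in intermediate 13 only; none of its atoms remain in 14)
Why: Proposed new method: zerovalent nickel and Me3SiCl turn the enal into a 1-(silyloxy)allyl complex of divalent nickel, a homoenolate equivalent that is nucleophilic at the β-carbon C2 and is alkenylated by 2-bromopropene with Mn as terminal reductant, so that two carbons that are both electrophiles are joined with reversed polarity at the enal; the closest known reaction type is the nickel-mediated and nickel-catalysed reductive conjugate addition of aryl and alkenyl halides to enals and enones through silyloxyallyl nickel intermediates, made enantioselective here by the C2-symmetric bis(oxazoline) ligand, which discriminates the two enantiotopic faces of the flat cyclobutene at C2 (set as R), while C1 is set trans (R) to the new group by base equilibration of the aldehyde during desilylation.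

**Step 6**
Reactants: 4 5,7-dihydroxy-2,2-dimethylchroman-4-one; 14 (1R,2R)-3,3-dimethyl-2-(prop-1-en-2-yl)cyclobutane-1-carbaldehyde
Product: 16 6-{[(1S,2R)-3,3-dimethyl-2-(prop-1-en-2-yl)cyclobutyl]methyl}-5,7-dihydroxy-2,2-dimethylchroman-4-one, via alkylidene dione 15 (not isolated)
Conditions: L-proline (30 mol %), Hantzsch ester (diethyl 2,6-dimethyl-1,4-dihydropyridine-3,5-dicarboxylate), EtOH, 40 °C
Reagents that add atoms: none
Why: Organocatalytic reductive alkylation (Knoevenagel condensation then Hantzsch ester transfer hydrogenation): the proline iminium of 14 is attacked at C6, the 1,3-diketone-like carbon flanked by two free hydroxyls (C8 has only one, and Mannich reactions of 5,7-dihydroxyflavanones likewise go to C6), and the resulting alkylidene dione 15 takes up hydride at the exocyclic carbon; no new stereocentre forms and the epimerisable cyclobutane C1 stays trans.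

**Step 7**
Reactants: 16 6-{[(1S,2R)-3,3-dimethyl-2-(prop-1-en-2-yl)cyclobutyl]methyl}-5,7-dihydroxy-2,2-dimethylchroman-4-one; 17 (2E)-hex-2-enal
Product: 18 (10R)-6-{[(1S,2R)-3,3-dimethyl-2-(prop-1-en-2-yl)cyclobutyl]methyl}-5-hydroxy-2,2-dimethyl-10-propyl-2,3,9,10-tetrahydro-4H,8H-pyrano[2,3-f]chromene-4,8-dione (the O7/C8-fused δ-lactone)
Conditions: (5aS,10bR)-2-mesityl-5a,10b-dihydro-4H,6H-indeno[2,1-b][1,2,4]triazolo[4,3-d][1,4]oxazin-2-ium tetrafluoroborate (10 mol %), DBU (20 mol %), 3,3',5,5'-tetra-tert-butyl-4,4'-diphenoquinone, toluene, 23 °C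
Reagents that add atoms: none
Why: N-heterocyclic carbene-catalysed oxidative [3+3] annulation: the enal is oxidised on the chiral triazolylidene to an α,β-unsaturated acyl azolium, the phenol adds through its only free ring carbon C8 to the β-carbon under catalyst control (sets 10R, the later 3R centre of the hexanoic acid), and O7 closes the lactone and releases the carbene.

**Step 8**
Reactants: 18 the lactone from step 7; 19 3-methylbut-2-en-1-yl acetate (prenyl acetate)
Product: 21 (3R)-3-[(6R)-6-{[(1S,2R)-3,3-dimethyl-2-(prop-1-en-2-yl)cyclobutyl]methyl}-5-hydroxy-2,2-dimethyl-6-(3-methylbut-2-en-1-yl)-4,7-dioxo-3,4,6,7-tetrahydro-2H-chromen-8-yl]hexanoic acid (target CNP0358381.1), via trilithium seco-acid salt 20 (not isolated)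
Conditions: LiOH·H2O (3.0 equiv), THF/H2O, 0 °C; then 19, [Pd(C3H5)Cl]2 (2.5 mol %), trans-N,N'-bis[2-(diphenylphosphanyl)benzoyl]cyclohexane-1,2-diamine (6 mol %, the enantiomer that gives 6R), 0 → 23 °C; then 0.5 M HCl, 0 °C
Reagents that add atoms: lithium hydroxide [Li+].[OH-]
Why: Hydroxide opens the aryl lactone to trianion 20, whose most nucleophilic carbon C6 (between two oxygens) attacks the unsubstituted terminus of the π-prenyl complex of divalent palladium in a dearomatising Tsuji–Trost asymmetric allylic alkylation (carboxylate O-prenylation is reversible under palladium), the chiral diphosphine selecting the face of the planar nucleophile that gives 6R, and acidification frees the acid, which cannot relactonise because C7 is now a ketone.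

**Compound list**
1 | phloroglucinol (benzene-1,3,5-triol) | Oc1cc(O)cc(O)c1 | starting material
2 | 3-methylbut-2-enoic acid | CC(C)=CC(=O)O | starting material
3 | 3-methyl-1-(2,4,6-trihydroxyphenyl)but-2-en-1-one (aryl enone, not isolated) | CC(C)=CC(=O)c1c(O)cc(O)cc1O | intermediate
4 | 5,7-dihydroxy-2,2-dimethylchroman-4-one | CC1(C)CC(=O)c2c(O)cc(O)cc2O1 | intermediate
5 | N,N,2-trimethylprop-1-en-1-amine | CC(C)=CN(C)C | starting material
6 | acrylonitrile | C=CC#N | starting material
7 | 2-(dimethylamino)-3,3-dimethylcyclobutane-1-carbonitrile (racemic cis/trans mixture) | CN(C)C1C(C#N)CC1(C)C | intermediate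
8 | 2-cyano-N,N,N,4,4-pentamethylcyclobutan-1-aminium iodide (not isolated) | C[N+](C)(C)C1C(C#N)CC1(C)C.[I-] | intermediate
9 | 3,3-dimethylcyclobut-1-ene-1-carbonitrile | N#CC1=CC(C)(C)C1 | intermediate
10 | N-[bis(2-methylpropyl)alumanyl]-1-(3,3-dimethylcyclobut-1-en-1-yl)methanimine (not isolated) | CC(C)C[Al](CC(C)C)N=CC1=CC(C)(C)C1 | intermediate
11 | 3,3-dimethylcyclobut-1-ene-1-carbaldehyde | O=CC1=CC(C)(C)C1 | intermediate
12 | 2-bromopropene | C=C(C)Br | starting material
13 | {[(2R)-3,3-dimethyl-2-(prop-1-en-2-yl)cyclobutylidene]methoxy}trimethylsilane (E/Z mixture, not isolated) | C=C(C)[C@H]1C(=CO[Si](C)(C)C)CC1(C)C | intermediate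
14 | (1R,2R)-3,3-dimethyl-2-(prop-1-en-2-yl)cyclobutane-1-carbaldehyde | C=C(C)[C@H]1[C@H](C=O)CC1(C)C | intermediate
15 | 6-{[(1S,2R)-3,3-dimethyl-2-(prop-1-en-2-yl)cyclobutyl]methylidene}-5-hydroxy-2,2-dimethyl-2,3-dihydro-4H-chromene-4,7(6H)-dione (alkene isomers, not isolated) | C=C(C)[C@H]1[C@H](C=C2C(=O)C=C3OC(C)(C)CC(=O)C3=C2O)CC1(C)C | intermediate
16 | 6-{[(1S,2R)-3,3-dimethyl-2-(prop-1-en-2-yl)cyclobutyl]methyl}-5,7-dihydroxy-2,2-dimethylchroman-4-one | C=C(C)[C@H]1[C@H](Cc2c(O)cc3OC(C)(C)CC(=O)c3c2O)CC1(C)C | intermediate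
17 | (2E)-hex-2-enal | CCC/C=C/C=O | starting material
18 | (10R)-6-{[(1S,2R)-3,3-dimethyl-2-(prop-1-en-2-yl)cyclobutyl]methyl}-5-hydroxy-2,2-dimethyl-10-propyl-2,3,9,10-tetrahydro-4H,8H-pyrano[2,3-f]chromene-4,8-dione | C=C(C)[C@H]1[C@H](Cc2c(O)c3C(=O)CC(C)(C)Oc3c4c2OC(=O)C[C@H]4CCC)CC1(C)C | intermediate
19 | 3-methylbut-2-en-1-yl acetate (prenyl acetate) | CC(C)=CCOC(C)=O | starting material
20 | trilithium (3R)-3-[6-{[(1S,2R)-3,3-dimethyl-2-(prop-1-en-2-yl)cyclobutyl]methyl}-2,2-dimethyl-5,7-dioxido-4-oxochroman-8-yl]hexanoate (not isolated) | C=C(C)[C@H]1[C@H](Cc2c([O-])c3C(=O)CC(C)(C)Oc3c([C@H](CCC)CC(=O)[O-])c2[O-])CC1(C)C.[Li+].[Li+].[Li+] | intermediate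
21 | (3R)-3-[(6R)-6-{[(1S,2R)-3,3-dimethyl-2-(prop-1-en-2-yl)cyclobutyl]methyl}-5-hydroxy-2,2-dimethyl-6-(3-methylbut-2-en-1-yl)-4,7-dioxo-3,4,6,7-tetrahydro-2H-chromen-8-yl]hexanoic acid | C=C(C)[C@H]1[C@H](C[C@]2(CC=C(C)C)C(=O)C([C@H](CCC)CC(=O)O)=C3OC(C)(C)CC(=O)C3=C2O)CC1(C)C | target

**Step count and risks**
Total step count: 8. Longest linear sequence: 7 steps (steps 2 to 8, from 5 and 6 to 21); step 1 is the only side branch.

Step 5 is the most likely to fail. The enantioselective version of the nickel homoenolate alkenylation is unprecedented, and the β-carbon sits next to a quaternary centre. The fallback keeps the same polarity reversal but separates stereocentre formation from C–C bond formation. It sets out from nitrile 9. Copper-catalysed enantioselective conjugate borylation (CuCl, NaOtBu, the DTBM-SEGPHOS enantiomer that delivers 2S, B2pin2, MeOH, THF, then base equilibration to trans) gives the boron homoenolate (1R,2S)-3,3-dimethyl-2-(4,4,5,5-tetramethyl-1,3,2-dioxaborolan-2-yl)cyclobutane-1-carbonitrile F1. Stereoretentive Suzuki–Miyaura coupling with 12 (Pd(OAc)2, RuPhos, K2CO3, toluene/H2O, 80 °C) gives (1R,2R)-3,3-dimethyl-2-(prop-1-en-2-yl)cyclobutane-1-carbonitrile F2. iBu2AlH at −78 °C gives the N-alumino imine N-[bis(2-methylpropyl)alumanyl]-1-[(1R,2R)-3,3-dimethyl-2-(prop-1-en-2-yl)cyclobutyl]methanimine F3 (not isolated), and cold dilute HCl hydrolyses it to aldehyde 14, where the route is rejoined.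

Step 6 is the second risk, because condensation could occur at C8 instead of C6 or at both. The fallback reverses the order of the two ring substitutions, so that the side chain is placed first by O-to-C transfer from the free 7-OH and the cyclobutane unit then has only one site left. It sets out from 4 and 17. The carbene-catalysed annulation of step 7 is run on 4; the acyl group is taken up at the non-chelated 7-OH and passed to C8, as [3,3] shifts of 7-O-allyl-5-hydroxychromanones favour C8. This gives (10R)-5-hydroxy-2,2-dimethyl-10-propyl-2,3,9,10-tetrahydro-4H,8H-pyrano[2,3-f]chromene-4,8-dione F4. Reductive alkylation of its single remaining ring C–H with 14 under the step 6 conditions passes through the quinone methide (10R)-6-{[(1S,2R)-3,3-dimethyl-2-(prop-1-en-2-yl)cyclobutyl]methylidene}-2,2-dimethyl-10-propyl-2,3,9,10-tetrahydro-4H,8H-pyrano[2,3-f]chromene-4,5,8(6H)-trione F5 (not isolated) and comes back to the route at 18.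

Step 8 is the third risk: face selectivity at C6 must come from the catalyst alone, in a one-pot aqueous medium, on a trianion. The fallback masks the acid and replaces palladium control by chiral ion-pair control. It sets out from 18. NaOMe in MeOH at 0 °C opens the lactone to methyl (3R)-3-[6-{[(1S,2R)-3,3-dimethyl-2-(prop-1-en-2-yl)cyclobutyl]methyl}-5,7-dihydroxy-2,2-dimethyl-4-oxochroman-8-yl]hexanoate F6. Solid–liquid phase-transfer C-alkylation with prenyl bromide (CsOH·H2O, N-(9-anthracenylmethyl)cinchonidinium bromide, toluene, −40 °C) gives methyl (3R)-3-[(6R)-6-{[(1S,2R)-3,3-dimethyl-2-(prop-1-en-2-yl)cyclobutyl]methyl}-5-hydroxy-2,2-dimethyl-6-(3-methylbut-2-en-1-yl)-4,7-dioxo-3,4,6,7-tetrahydro-2H-chromen-8-yl]hexanoate F7. LiOH in THF/H2O, then cold dilute HCl, comes back to the route at 21.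

**Further compounds**
F1 | step 5 | (1R,2S)-3,3-dimethyl-2-(4,4,5,5-tetramethyl-1,3,2-dioxaborolan-2-yl)cyclobutane-1-carbonitrile | CC1(C)OB(OC1(C)C)[C@H]2[C@H](C#N)CC2(C)C
F2 | step 5 | (1R,2R)-3,3-dimethyl-2-(prop-1-en-2-yl)cyclobutane-1-carbonitrile | C=C(C)[C@H]1[C@H](C#N)CC1(C)C
F3 | step 5 | N-[bis(2-methylpropyl)alumanyl]-1-[(1R,2R)-3,3-dimethyl-2-(prop-1-en-2-yl)cyclobutyl]methanimine | C=C(C)[C@H]1[C@H](C=N[Al](CC(C)C)CC(C)C)CC1(C)C
F4 | step 6 | (10R)-5-hydroxy-2,2-dimethyl-10-propyl-2,3,9,10-tetrahydro-4H,8H-pyrano[2,3-f]chromene-4,8-dione | Oc1cc2OC(=O)C[C@@H](CCC)c2c2OC(C)(C)CC(=O)c12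
F5 | step 6 | (10R)-6-{[(1S,2R)-3,3-dimethyl-2-(prop-1-en-2-yl)cyclobutyl]methylidene}-2,2-dimethyl-10-propyl-2,3,9,10-tetrahydro-4H,8H-pyrano[2,3-f]chromene-4,5,8(6H)-trione | C=C(C)[C@H]1[C@H](C=C2C(=O)C3=C(OC(C)(C)CC3=O)C4=C2OC(=O)C[C@H]4CCC)CC1(C)C
F6 | step 8 | methyl (3R)-3-[6-{[(1S,2R)-3,3-dimethyl-2-(prop-1-en-2-yl)cyclobutyl]methyl}-5,7-dihydroxy-2,2-dimethyl-4-oxochroman-8-yl]hexanoate | C=C(C)[C@H]1[C@H](Cc2c(O)c3C(=O)CC(C)(C)Oc3c([C@H](CCC)CC(=O)OC)c2O)CC1(C)C
F7 | step 8 | methyl (3R)-3-[(6R)-6-{[(1S,2R)-3,3-dimethyl-2-(prop-1-en-2-yl)cyclobutyl]methyl}-5-hydroxy-2,2-dimethyl-6-(3-methylbut-2-en-1-yl)-4,7-dioxo-3,4,6,7-tetrahydro-2H-chromen-8-yl]hexanoate | C=C(C)[C@H]1[C@H](C[C@]2(CC=C(C)C)C(=O)C([C@H](CCC)CC(=O)OC)=C3OC(C)(C)CC(=O)C3=C2O)CC1(C)C
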